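**Strategy**

Everything rests on opening ring C at the C2=C3 enol ether double bond. C3 carries the methoxy group, while C2 carries ring B and is bound to O1; O1–C2 can therefore be laid down beforehand as a 3-methoxy-4-prenyloxybenzoate on the ring A oxygen that neighbours the C8 methoxy group, and C3 can be attached to the C4 carbonyl as an α-methoxy acylphosphorane. One intramolecular Wittig olefination of that ester carbonyl then closes ring C and delivers the 3-methoxyflavone at the final oxidation level. The precursor is a pentasubstituted ring A benzene bearing the aryl ester, the ylide-bearing acyl group and two methoxymethyl ethers; its regiochemistry is fixed earlier by a phenol-directed ortho-formylation.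

Key step: step 11

Assumption: the stabilised ylide 18 is taken to survive aqueous work-up and a quick filtration; if part of it has already closed to 19 by then, the mixture is carried into step 11 as it is.

No compound on the main route has a stereocentre or a stereogenic double bond. The formyl carbon of 1 is deliberately converted into the C8 oxygen; the C4 carbon is introduced later, ortho to the O1 phenol.

**Route**

Step 1
Reactants: 1 2,4,6-trihydroxybenzaldehyde
Product: 2 2-hydroxy-4,6-bis(methoxymethoxy)benzaldehyde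
Conditions: MOMCl (2.2 equiv), i-Pr2NEt, CH2Cl2, 0 °C → rt
Reagents that add atoms: chloromethyl methyl ether, COCCl
Why: Williamson-type O-alkylation with the chloromethyl ether takes the 4-hydroxyl and one ortho hydroxyl, after which the remaining ortho hydroxyl is locked in a hydrogen bond to the formyl group and stays free under amine base.

Step 2
Reactants: 2 2-hydroxy-4,6-bis(methoxymethoxy)benzaldehyde
Product: 3 2-(benzyloxy)-4,6-bis(methoxymethoxy)benzaldehyde
Conditions: BnBr, K2CO3, DMF, 60 °C
Reagents that add atoms: benzyl bromide, BrCc1ccccc1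
Why: Williamson etherification of the chelated phenol needs carbonate in a dipolar solvent but meets no competing nucleophile, and the benzyl group marks the oxygen that will become O1.

Step 3
Reactants: 3 2-(benzyloxy)-4,6-bis(methoxymethoxy)benzaldehyde
Product: 5 2-(benzyloxy)-4,6-bis(methoxymethoxy)phenol, via aryl formate 4 (not isolated)
Conditions: mCPBA, CH2Cl2, 0 °C → rt; then K2CO3 (cat.), MeOH, rt
Reagents that add atoms: 3-chloroperoxybenzoic acid, O=C(OO)c1cccc(Cl)c1
Why: Baeyer–Villiger oxidation of an electron-rich benzaldehyde (Dakin-type) makes the trioxygenated aryl group migrate to oxygen, and base-catalysed methanolysis of the aryl formate then turns the former formyl position into the future C8 oxygen without touching the ethers.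

Step 4
Reactants: 5 2-(benzyloxy)-4,6-bis(methoxymethoxy)phenol
Product: 6 1-(benzyloxy)-2-methoxy-3,5-bis(methoxymethoxy)benzene
Conditions: MeI, K2CO3, acetone, reflux
Reagents that add atoms: iodomethane, CI
Why: Williamson methylation of the only free phenol places the methoxy group between the benzyloxy group and an acetal, which is the arrangement required at C8.

Step 5
Reactants: 6 1-(benzyloxy)-2-methoxy-3,5-bis(methoxymethoxy)benzene
Product: 7 2-methoxy-3,5-bis(methoxymethoxy)phenol
Conditions: H2 (1 atm), Pd/C, EtOAc, rt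
Reagents that add atoms: none
Why: Catalytic hydrogenolysis cleaves only the benzylic C–O bond, since the acetals and the methyl ether are inert and no alkene is present yet.

Step 6
Reactants: 7 2-methoxy-3,5-bis(methoxymethoxy)phenol
Product: 8 2-hydroxy-3-methoxy-4,6-bis(methoxymethoxy)benzaldehyde
Conditions: MgCl2, Et3N, (CH2O)n, MeCN, 80 °C
Reagents that add atoms: paraformaldehyde (as formaldehyde), C=O
Why: Magnesium-mediated ortho-formylation (Casnati–Skattebøl) delivers formaldehyde from the magnesium phenoxide to the single free ortho carbon and oxidises the benzylic alkoxide by hydride transfer to a second formaldehyde, so the future C4 carbon can only enter next to the O1 oxygen.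

Step 7
Reactants: 9 vanillic acid; 10 prenyl bromide
Product: 12 3-methoxy-4-[(3-methylbut-2-en-1-yl)oxy]benzoic acid, via prenyl ester 11 (not isolated)
Conditions: K2CO3, DMF, 50 °C; then NaOH, MeOH/H2O, 50 °C; then 1 M HCl, 0 °C, to pH 3
Reagents that add atoms: prenyl bromide, CC(C)=CCBr; sodium hydroxide, [Na+].[OH-]
Why: Double Williamson alkylation of phenoxide and carboxylate by the allylic bromide followed by saponification of the prenyl ester gives the ring B acid, and the cold, brief acidification spares the prenyl ether.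

Step 8
Reactants: 8 2-hydroxy-3-methoxy-4,6-bis(methoxymethoxy)benzaldehyde; 12 3-methoxy-4-[(3-methylbut-2-en-1-yl)oxy]benzoic acid
Product: 13 2-formyl-6-methoxy-3,5-bis(methoxymethoxy)phenyl 3-methoxy-4-[(3-methylbut-2-en-1-yl)oxy]benzoate
Conditions: DCC, DMAP, CH2Cl2, 0 °C → rt
Reagents that add atoms: none
Why: Steglich esterification relays the O-acylisourea of 12 through an acylpyridinium ion to the acidic, chelated phenol of 8, setting the O1–C2 bond under conditions harmless to the acetals, the aldehyde and the prenyl ether.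

Step 9
Reactants: 13 2-formyl-6-methoxy-3,5-bis(methoxymethoxy)phenyl 3-methoxy-4-[(3-methylbut-2-en-1-yl)oxy]benzoate
Product: 14 3-methoxy-2-({3-methoxy-4-[(3-methylbut-2-en-1-yl)oxy]benzoyl}oxy)-4,6-bis(methoxymethoxy)benzoic acid
Conditions: NaClO2, NaH2PO4, 2-methyl-2-butene (large excess), t-BuOH/THF/H2O, 0 °C → rt
Reagents that add atoms: sodium chlorite, [Na+].[O-]Cl=O
Why: Pinnick oxidation converts the aldehyde into the acid near pH 4, where the aryl ester and the acetals persist, while the excess 2-methyl-2-butene intercepts hypochlorous acid before it reaches the prenyl alkene or the electron-rich rings.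

Step 10
Reactants: 14 3-methoxy-2-({3-methoxy-4-[(3-methylbut-2-en-1-yl)oxy]benzoyl}oxy)-4,6-bis(methoxymethoxy)benzoic acid; 15 (methoxymethyl)triphenylphosphonium chloride
Product: 18 6-methoxy-3,5-bis(methoxymethoxy)-2-[methoxy(triphenylphosphoranylidene)acetyl]phenyl 3-methoxy-4-[(3-methylbut-2-en-1-yl)oxy]benzoate, via acid chloride 16 (not isolated), via methoxymethylene ylide 17 (not isolated)
Conditions: 14, 1-chloro-N,N,2-trimethylprop-1-en-1-amine (1.05 equiv), CH2Cl2, 0 °C → rt; solution added to 17 [15 (2.1 equiv), NaN(SiMe3)2 (2.05 equiv), THF, 0 °C] at −78 °C → 0 °C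
Reagents that add atoms: (methoxymethyl)triphenylphosphonium chloride, COC[P+](c1ccccc1)(c1ccccc1)c1ccccc1.[Cl-]
Why: C-acylation of a phosphorus ylide by an acyl chloride with transylidation: the chloroenamine gives the chloride without releasing HCl, the first equivalent of ylide attacks it at −78 °C far faster than the deactivated aryl ester, and the second equivalent deprotonates the acylphosphonium salt to the stabilised ylide.

Step 11
Reactants: 18 6-methoxy-3,5-bis(methoxymethoxy)-2-[methoxy(triphenylphosphoranylidene)acetyl]phenyl 3-methoxy-4-[(3-methylbut-2-en-1-yl)oxy]benzoate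
Product: 19 3,8-dimethoxy-5,7-bis(methoxymethoxy)-2-{3-methoxy-4-[(3-methylbut-2-en-1-yl)oxy]phenyl}-4H-chromen-4-one
Conditions: PhMe (dilute), 110 °C, N2
Reagents that add atoms: none
Why: The ylide carbon of the α-methoxy acylphosphorane (future C3) adds to the carbonyl carbon of the aroyl ester on the neighbouring ring A oxygen (future C2), and the oxaphosphetane collapses with loss of triphenylphosphine oxide to the C2=C3 double bond; the closest known reaction is the intramolecular Wittig olefination of ester carbonyls by acylphosphoranes of O-acylsalicylic acids, which gives chromones and flavones. Ring C, the six-membered pyranone, closes by a 6-exo-trig attack in which the ester C=O lies outside the forming ring, and the O1–C2 bond is never broken. No stereocentre is formed. The step needs one carbonyl only to be olefinated and O1 to be the oxygen next to the 8-methoxy group: the single ester of the molecule sits on exactly that oxygen, ortho to the acylphosphorane, while the other ortho oxygen (future O5) is an acetal and offers no carbonyl. Donation from the α-methoxy group raises the nucleophilicity of the stabilised ylide and brings in the 3-methoxy group directly, and 110 °C lies below the range in which aryl prenyl ethers usually undergo Claisen rearrangement.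

Step 12
Reactants: 19 3,8-dimethoxy-5,7-bis(methoxymethoxy)-2-{3-methoxy-4-[(3-methylbut-2-en-1-yl)oxy]phenyl}-4H-chromen-4-one
Product: 21 5,7-dihydroxy-3,8-dimethoxy-2-{3-methoxy-4-[(3-methylbut-2-en-1-yl)oxy]phenyl}-4H-chromen-4-one, via bis-silyl ether 20 (not isolated)
Conditions: TMSOTf (4 equiv), 2,2'-bipyridyl (6 equiv), MeCN, 0 °C → rt; then H2O, rt
Reagents that add atoms: none
Why: Silyl triflate–bipyridyl cleavage of aromatic methoxymethyl ethers converts both acetals into trimethylsilyl ethers that water hydrolyses, and because the bipyridyl buffers the medium throughout, no free strong acid able to ionise the prenyl ether is present.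

**Compound list**

1 | 2,4,6-trihydroxybenzaldehyde | O=Cc1c(O)cc(O)cc1O | starting material
2 | 2-hydroxy-4,6-bis(methoxymethoxy)benzaldehyde | O=Cc1c(O)cc(OCOC)cc1OCOC | intermediate
3 | 2-(benzyloxy)-4,6-bis(methoxymethoxy)benzaldehyde | O=Cc1c(OCc2ccccc2)cc(OCOC)cc1OCOC | intermediate
4 | 2-(benzyloxy)-4,6-bis(methoxymethoxy)phenyl formate | O=COc1c(OCc2ccccc2)cc(OCOC)cc1OCOC | intermediate (not isolated)
5 | 2-(benzyloxy)-4,6-bis(methoxymethoxy)phenol | Oc1c(OCc2ccccc2)cc(OCOC)cc1OCOC | intermediate
6 | 1-(benzyloxy)-2-methoxy-3,5-bis(methoxymethoxy)benzene | COc1c(OCc2ccccc2)cc(OCOC)cc1OCOC | intermediate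
7 | 2-methoxy-3,5-bis(methoxymethoxy)phenol | COc1c(O)cc(OCOC)cc1OCOC | intermediate
8 | 2-hydroxy-3-methoxy-4,6-bis(methoxymethoxy)benzaldehyde | COc1c(O)c(C=O)c(OCOC)cc1OCOC | intermediate
9 | vanillic acid (4-hydroxy-3-methoxybenzoic acid) | COc1cc(C(=O)O)ccc1O | starting material
10 | prenyl bromide (1-bromo-3-methylbut-2-ene) | CC(C)=CCBr | starting material
11 | 3-methylbut-2-en-1-yl 3-methoxy-4-[(3-methylbut-2-en-1-yl)oxy]benzoate | COc1cc(C(=O)OCC=C(C)C)ccc1OCC=C(C)C | intermediate (not isolated)
12 | 3-methoxy-4-[(3-methylbut-2-en-1-yl)oxy]benzoic acid | COc1cc(C(=O)O)ccc1OCC=C(C)C | intermediate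
13 | 2-formyl-6-methoxy-3,5-bis(methoxymethoxy)phenyl 3-methoxy-4-[(3-methylbut-2-en-1-yl)oxy]benzoate | COCOc1cc(OCOC)c(C=O)c(OC(=O)c2ccc(OCC=C(C)C)c(OC)c2)c1OC | intermediate
14 | 3-methoxy-2-({3-methoxy-4-[(3-methylbut-2-en-1-yl)oxy]benzoyl}oxy)-4,6-bis(methoxymethoxy)benzoic acid | COCOc1cc(OCOC)c(C(=O)O)c(OC(=O)c2ccc(OCC=C(C)C)c(OC)c2)c1OC | intermediate
15 | (methoxymethyl)triphenylphosphonium chloride | COC[P+](c1ccccc1)(c1ccccc1)c1ccccc1.[Cl-] | starting material
16 | 3-methoxy-2-({3-methoxy-4-[(3-methylbut-2-en-1-yl)oxy]benzoyl}oxy)-4,6-bis(methoxymethoxy)benzoyl chloride | COCOc1cc(OCOC)c(C(=O)Cl)c(OC(=O)c2ccc(OCC=C(C)C)c(OC)c2)c1OC | intermediate (not isolated)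
17 | (methoxymethylene)triphenylphosphorane | COC=P(c1ccccc1)(c1ccccc1)c1ccccc1 | intermediate (not isolated)
18 | 6-methoxy-3,5-bis(methoxymethoxy)-2-[methoxy(triphenylphosphoranylidene)acetyl]phenyl 3-methoxy-4-[(3-methylbut-2-en-1-yl)oxy]benzoate | COCOc1cc(OCOC)c(C(=O)C(OC)=P(c2ccccc2)(c2ccccc2)c2ccccc2)c(OC(=O)c2ccc(OCC=C(C)C)c(OC)c2)c1OC | intermediate
19 | 3,8-dimethoxy-5,7-bis(methoxymethoxy)-2-{3-methoxy-4-[(3-methylbut-2-en-1-yl)oxy]phenyl}-4H-chromen-4-one | COCOc1cc(OCOC)c2c(=O)c(OC)c(-c3ccc(OCC=C(C)C)c(OC)c3)oc2c1OC | intermediate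
20 | 3,8-dimethoxy-2-{3-methoxy-4-[(3-methylbut-2-en-1-yl)oxy]phenyl}-5,7-bis(trimethylsilyloxy)-4H-chromen-4-one | C[Si](C)(C)Oc1cc(O[Si](C)(C)C)c2c(=O)c(OC)c(-c3ccc(OCC=C(C)C)c(OC)c3)oc2c1OC | intermediate (not isolated)
21 | 5,7-dihydroxy-3,8-dimethoxy-2-{3-methoxy-4-[(3-methylbut-2-en-1-yl)oxy]phenyl}-4H-chromen-4-one (5,7-dihydroxy-3,8,3'-trimethoxy-4'-prenyloxyflavone) | COc1cc(-c2oc3c(OC)c(O)cc(O)c3c(=O)c2OC)ccc1OCC=C(C)C | target

**Step count and risks**

Total step count: 12. Longest linear sequence: 11 steps (1 to 21 through steps 1–6 and 8–12); step 7 is a one-step branch to acid 12.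

Steps most likely to fail:

1. Step 11. The fully substituted, stabilised ylide may add too slowly to the electron-rich, hindered ester carbonyl, and forcing the temperature would invite Claisen rearrangement of the prenyl ether or loss of the acetals. The fallback sets out from acid 14 (through its chloride 16, made as in step 10) and comes back at 19; it replaces the ylide by a ketone enolate as the C3 nucleophile. Stille coupling of 16 with tributyl(methoxymethyl)stannane (PdCl2(PPh3)2 cat., THF, 60 °C) should give the α-methoxy ketone 6-methoxy-2-(methoxyacetyl)-3,5-bis(methoxymethoxy)phenyl 3-methoxy-4-[(3-methylbut-2-en-1-yl)oxy]benzoate F1. LiN(SiMe3)2 in THF (−78 → 0 °C) should then move the aroyl group from O1 to C3 by Baker–Venkataraman rearrangement, giving the diketone 1-[2-hydroxy-3-methoxy-4,6-bis(methoxymethoxy)phenyl]-2-methoxy-3-{3-methoxy-4-[(3-methylbut-2-en-1-yl)oxy]phenyl}propane-1,3-dione F2 (racemic, enolisable). Buffered cyclodehydration (NaOAc, AcOH, 80 °C) should close ring C through the only free phenol and reach 19.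

2. Step 10. The non-stabilised ylide may not discriminate fully between the hindered acid chloride and the aryl ester (aroyl transfer to the ylide with release of the ring A phenoxide), and the chloride may degrade through participation of its ortho oxygen substituents before it is intercepted. The fallback sets out from salicylaldehyde 8 and comes back at 18; it builds the acylphosphorane before the ester exists.
   - Benzylation (BnBr, K2CO3, DMF) should give 2-(benzyloxy)-3-methoxy-4,6-bis(methoxymethoxy)benzaldehyde F3.
   - Pinnick oxidation should give 2-(benzyloxy)-3-methoxy-4,6-bis(methoxymethoxy)benzoic acid F4.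
   - The chloroenamine of step 10 should convert it into 2-(benzyloxy)-3-methoxy-4,6-bis(methoxymethoxy)benzoyl chloride F5, which carries no competing ester.
   - Acylation of ylide 17 (2 equiv, −78 °C) should give 1-[2-(benzyloxy)-3-methoxy-4,6-bis(methoxymethoxy)phenyl]-2-methoxy-2-(triphenylphosphoranylidene)ethan-1-one F6.
   - Hydrogenolysis (H2, Pd/C, EtOAc) should free the O1 phenol in 1-[2-hydroxy-3-methoxy-4,6-bis(methoxymethoxy)phenyl]-2-methoxy-2-(triphenylphosphoranylidene)ethan-1-one F7.
   - Steglich esterification of F7 with acid 12 (DCC, DMAP, CH2Cl2) should then give 18.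

3. Step 6. Formylation at a carbon flanked by the phenol and an acetal may stall or run on to methoxymethylated by-products, and MgCl2 may chelate and loosen the neighbouring acetal. The fallback sets out from phenol 7 and comes back at 8; it installs the carbon at the alcohol oxidation level under boron templating. Phenylboronic acid, paraformaldehyde and catalytic propionic acid in refluxing toluene (water removed) should give, strictly at the free ortho position, the cyclic boronate 8-methoxy-5,7-bis(methoxymethoxy)-2-phenyl-4H-1,3,2-benzodioxaborinine F8. Exchange with 2,2-dimethylpropane-1,3-diol (THF, rt) should release 2-(hydroxymethyl)-6-methoxy-3,5-bis(methoxymethoxy)phenol F9, and MnO2 in CH2Cl2 should oxidise the benzylic alcohol to 8.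

Further compounds
F1 | step 11 | 6-methoxy-2-(methoxyacetyl)-3,5-bis(methoxymethoxy)phenyl 3-methoxy-4-[(3-methylbut-2-en-1-yl)oxy]benzoate | COCOc1cc(OCOC)c(C(=O)COC)c(OC(=O)c2ccc(OCC=C(C)C)c(OC)c2)c1OC
F2 | step 11 | 1-[2-hydroxy-3-methoxy-4,6-bis(methoxymethoxy)phenyl]-2-methoxy-3-{3-methoxy-4-[(3-methylbut-2-en-1-yl)oxy]phenyl}propane-1,3-dione (racemic) | COCOc1cc(OCOC)c(C(=O)C(OC)C(=O)c2ccc(OCC=C(C)C)c(OC)c2)c(O)c1OC
F3 | step 10 | 2-(benzyloxy)-3-methoxy-4,6-bis(methoxymethoxy)benzaldehyde | COc1c(OCc2ccccc2)c(C=O)c(OCOC)cc1OCOC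
F4 | step 10 | 2-(benzyloxy)-3-methoxy-4,6-bis(methoxymethoxy)benzoic acid | COc1c(OCc2ccccc2)c(C(=O)O)c(OCOC)cc1OCOC
F5 | step 10 | 2-(benzyloxy)-3-methoxy-4,6-bis(methoxymethoxy)benzoyl chloride | COc1c(OCc2ccccc2)c(C(=O)Cl)c(OCOC)cc1OCOC
F6 | step 10 | 1-[2-(benzyloxy)-3-methoxy-4,6-bis(methoxymethoxy)phenyl]-2-methoxy-2-(triphenylphosphoranylidene)ethan-1-one | COc1c(OCc2ccccc2)c(C(=O)C(OC)=P(c2ccccc2)(c2ccccc2)c2ccccc2)c(OCOC)cc1OCOC
F7 | step 10 | 1-[2-hydroxy-3-methoxy-4,6-bis(methoxymethoxy)phenyl]-2-methoxy-2-(triphenylphosphoranylidene)ethan-1-one | COc1c(O)c(C(=O)C(OC)=P(c2ccccc2)(c2ccccc2)c2ccccc2)c(OCOC)cc1OCOC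
F8 | step 6 | 8-methoxy-5,7-bis(methoxymethoxy)-2-phenyl-4H-1,3,2-benzodioxaborinine | COc1c2OB(c3ccccc3)OCc2c(OCOC)cc1OCOC
F9 | step 6 | 2-(hydroxymethyl)-6-methoxy-3,5-bis(methoxymethoxy)phenol | COc1c(O)c(CO)c(OCOC)cc1OCOC
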